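**Retrosynthetic overview** (isoflavan numbering: ring C = O1, C2, C3, C4; ring A = C4a–C8a; ring B = C1'–C6')

- Feature: C3, the only stereocentre, carries ring B (C1') and the C4 methylene that leads to C4a of ring A. This 1-aryl-2-arylethyl unit is what a vinyl boronate gives when one aryl group shifts from boron to the boron-bearing carbon and a second aryl group is coupled to the terminal carbon.
- Key disconnection: C3–C1' (1,2-shift of ring B) and C4–C4a (reductive elimination from palladium) in one three-component coupling of the ring B aryllithium, vinylboronic acid pinacol ester and the ring A triflate. No ring closes here.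
- The C3–B bond is then exchanged with retention for the C2 methylene (homologation, oxidation). Ring C is the only ring made and is closed last at O1–C2; rings A and B both come from resorcinol.
- Ring B carries MOM acetals. Ring A carries SEM acetals, which direct lithiation like MOM but fall to fluoride, so that only the ring A phenols are free when ring C is closed (a free 2'-OH would close a five-membered ring instead).

Key step: step 7

Abbreviations: prenyl = 3-methylbut-2-en-1-yl; MOM = methoxymethyl; SEM = 2-(trimethylsilyl)ethoxymethyl.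

Remark (assumption): the ligand is the MandyPhos-type ferrocene 1,1'-bis[bis(4-methoxy-3,5-dimethylphenyl)phosphino]-2,2'-bis[α-(dimethylamino)benzyl]ferrocene. Which antipode gives (R)-16 is not asserted here; both are available, the one with that sense of induction is to be used, and the sense is to be checked on 19 after step 9.

**Route**

Step 1
Reactants: 1 resorcinol
Product: 2 1,3-bis(methoxymethoxy)benzene
Conditions: NaH (2.4 equiv), DMF, 0 °C; MOMCl (2.4 equiv), 0 °C to rt
Reagents that add atoms: chloromethyl methyl ether (MOMCl), COCCl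
Why: Williamson-type O-alkylation of the disodium resorcinolate by the reactive α-chloro ether should give the bis-acetal, whose two MOM groups later direct both lithiations of ring B.

Step 2
Reactants: 2 1,3-bis(methoxymethoxy)benzene, 3 prenyl bromide (1-bromo-3-methylbut-2-ene)
Product: 5 1,3-bis(methoxymethoxy)-2-prenylbenzene, via 2,6-bis(methoxymethoxy)phenyllithium 4 (not isolated)
Conditions: n-BuLi (1.1 equiv), THF, 0 °C to rt; CuI (10 mol%), then 3, –78 °C to rt
Reagents that add atoms: none
Why: Directed ortho-metalation occurs at C2, the position flanked by both acetal oxygens, and copper-catalysed SN2 allylation at the primary carbon of prenyl bromide should give the linear prenyl arene.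

Step 3
Reactants: 1 resorcinol
Product: 6 1,3-bis{[2-(trimethylsilyl)ethoxy]methoxy}benzene
Conditions: NaH (2.4 equiv), DMF, 0 °C; SEMCl (2.3 equiv), 0 °C to rt
Reagents that add atoms: 2-(trimethylsilyl)ethoxymethyl chloride (SEMCl), C[Si](C)(C)CCOCCl
Why: The same Williamson-type O-alkylation installs two SEM acetals, which direct ortho-lithiation as MOM does but can later be removed by fluoride without touching MOM.

Step 4
Reactants: 6 1,3-bis(SEM-oxy)benzene, 3 prenyl bromide
Product: 8 2-prenyl-1,3-bis{[2-(trimethylsilyl)ethoxy]methoxy}benzene, via 2,6-bis(SEM-oxy)phenyllithium 7 (not isolated)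
Conditions: n-BuLi (1.1 equiv), THF, 0 °C to rt; CuI (10 mol%), then 3, –78 °C to rt
Reagents that add atoms: none
Why: Directed ortho-metalation between the two acetal oxygens followed by copper-catalysed SN2 allylation, as in step 2.

Step 5
Reactants: 8 2-prenyl-1,3-bis(SEM-oxy)benzene
Product: 11 3-prenyl-2,4-bis{[2-(trimethylsilyl)ethoxy]methoxy}phenol, via ring A aryllithium 9 (not isolated), via lithium aryltrimethoxyborate 10 (not isolated)
Conditions: n-BuLi (1.2 equiv), THF, 0 °C to rt; B(OMe)3 (2 equiv), –78 °C to rt; 30% H2O2, aq NaOH, 0 °C; NH4Cl work-up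
Reagents that add atoms: hydrogen peroxide, OO
Why: A second directed ortho-metalation at C4 (C4 and C6 are equivalent), borate trapping and peroxide oxidation (boron-to-oxygen 1,2-shift) should place the third oxygen next to an acetal oxygen, alkaline peroxide leaving the unactivated trisubstituted alkene and the acetals alone.

Step 6
Reactants: 11 3-prenyl-2,4-bis(SEM-oxy)phenol
Product: 12 3-prenyl-2,4-bis{[2-(trimethylsilyl)ethoxy]methoxy}phenyl trifluoromethanesulfonate
Conditions: PhNTf2 (1.1 equiv), Et3N, DMAP (cat.), CH2Cl2, 0 °C to rt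
Reagents that add atoms: N-phenylbis(trifluoromethanesulfonimide), O=S(=O)(N(c1ccccc1)S(=O)(=O)C(F)(F)F)C(F)(F)F
Why: O-sulfonylation of the unhindered phenol with the mild triflating agent should not touch the alkene or the acetals and gives the halide-free electrophile the coupling needs.

Step 7
Reactants: 5 1,3-bis(methoxymethoxy)-2-prenylbenzene, 13 vinylboronic acid pinacol ester, 12 ring A triflate
Product: 16 2-[(1R)-1-[2,4-bis(methoxymethoxy)-3-prenylphenyl]-2-[3-prenyl-2,4-bis(SEM-oxy)phenyl]ethyl]-4,4,5,5-tetramethyl-1,3,2-dioxaborolane, via ring B aryllithium 14 (not isolated), via lithium vinylborate complex 15 (not isolated)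
Conditions: 5 (1.25 equiv), n-BuLi (1.2 equiv), THF, 0 °C to rt; 13 (1.2 equiv), 0 °C to rt; then 12 (1.0 equiv), Pd(OAc)2 (2 mol%), MandyPhos ligand (2.4 mol%), THF, 60 °C
Reagents that add atoms: none
Why: Aryllithium 14, made by directed ortho-metalation of 5 with a slight deficit of n-BuLi and so free of halide and of residual butyllithium, adds to vinyl boronate 13 to give the four-coordinate borate 15. Zerovalent palladium inserts into the C–O bond of triflate 12, and the resulting cationic aryl complex of divalent palladium binds the vinyl group of 15; ring B then shifts from boron to the adjacent carbon anti to palladium while palladium bonds the terminal carbon (C3–C1'), and reductive elimination forms C4–C4a. The closest known reaction type is the enantioselective palladium-catalysed conjunctive cross-coupling of vinylboron ate complexes with aryl triflates; no ring is closed. The C3 stereocentre is set in the 1,2-metallate shift by the chiral ferrocenyl bisphosphine on palladium, with the ligand antipode chosen to give the R boronate. The step needs the metallate shift to outrun direct Suzuki-type transfer of aryl or vinyl from boron to palladium, which the wide-bite-angle ligand, the non-coordinating triflate and the electron-rich, readily migrating ring B should secure; the prenyl alkenes are trisubstituted and unactivated and should not compete for palladium.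

Step 8
Reactants: 16 (R)-boronate
Product: 18 (2R)-2-[2,4-bis(methoxymethoxy)-3-prenylphenyl]-3-[3-prenyl-2,4-bis(SEM-oxy)phenyl]propan-1-ol, via homologated pinacol boronate 17 (not isolated)
Conditions: BrCH2Cl (3 equiv), n-BuLi (2.5 equiv), THF, –78 °C to rt; then 3 M aq NaOH, 30% H2O2, 0 °C to rt
Reagents that add atoms: bromochloromethane, ClCBr; hydrogen peroxide, OO
Why: Matteson homologation, in which chloromethyllithium generated in the presence of 16 adds to boron and the C3–B bond migrates to the new CH2 with loss of chloride and retention at C3, followed by peroxide oxidation of the primary C–B bond, so the configuration from step 7 is carried unchanged into the C2 alcohol.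

Step 9
Reactants: 18 (R)-alcohol
Product: 19 4-[(2R)-2-[2,4-bis(methoxymethoxy)-3-prenylphenyl]-3-hydroxypropyl]-2-prenylbenzene-1,3-diol
Conditions: TBAF (8 equiv), ethylenediamine (6 equiv), DMF, 45 °C; NH4Cl work-up
Reagents that add atoms: none
Why: Fluoride attack at silicon fragments both SEM acetals (β-elimination to ethene, then loss of formaldehyde, which the diamine traps before it can hydroxymethylate the resorcinol ring), freeing the C8a and C7 phenols while the silicon-free MOM ethers of ring B stay on.

Step 10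
Reactants: 19 diphenol alcohol
Product: 20 (3R)-3-[2,4-bis(methoxymethoxy)-3-prenylphenyl]-8-prenyl-3,4-dihydro-2H-chromen-7-ol
Conditions: PPh3 (1.5 equiv), DIAD (1.5 equiv), THF (0.01 M), 0 °C to rt
Reagents that add atoms: none
Why: Intramolecular Mitsunobu etherification, in which the C8a phenol displaces the activated primary oxygen at C2 in a 6-exo-tet closure of ring C; the C7 hydroxyl can only react between molecules and is held back by dilution, and C3 is not a reacting centre, so its configuration is kept.

Step 11
Reactants: 20 (3R)-chromanol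
Product: 21 Kanzonol X, 4-[(3R)-7-hydroxy-8-prenyl-3,4-dihydro-2H-chromen-3-yl]-2-prenylbenzene-1,3-diol
Conditions: 3 M aq HCl, MeOH, 40 °C, under argon, followed closely
Reagents that add atoms: none
Why: Acid-catalysed acetal exchange with methanol should remove both MOM groups as dimethoxymethane under conditions mild enough that protonation of the prenyl alkenes, which would lead to 2,2-dimethylchromans, stays slow.

**Compound list**

1 | resorcinol | Oc1cccc(O)c1 | starting material
2 | 1,3-bis(methoxymethoxy)benzene | COCOc1cccc(OCOC)c1 | intermediate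
3 | prenyl bromide (1-bromo-3-methylbut-2-ene) | CC(C)=CCBr | starting material
4 | 2,6-bis(methoxymethoxy)phenyllithium | [Li]c1c(OCOC)cccc1OCOC | intermediate
5 | 1,3-bis(methoxymethoxy)-2-prenylbenzene | COCOc1cccc(OCOC)c1CC=C(C)C | intermediate
6 | 1,3-bis{[2-(trimethylsilyl)ethoxy]methoxy}benzene | C[Si](C)(C)CCOCOc1cccc(OCOCC[Si](C)(C)C)c1 | intermediate
7 | 2,6-bis{[2-(trimethylsilyl)ethoxy]methoxy}phenyllithium | [Li]c1c(OCOCC[Si](C)(C)C)cccc1OCOCC[Si](C)(C)C | intermediate
8 | 2-prenyl-1,3-bis{[2-(trimethylsilyl)ethoxy]methoxy}benzene | C[Si](C)(C)CCOCOc1cccc(OCOCC[Si](C)(C)C)c1CC=C(C)C | intermediate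
9 | 3-prenyl-2,4-bis{[2-(trimethylsilyl)ethoxy]methoxy}phenyllithium (ring A aryllithium) | [Li]c1ccc(OCOCC[Si](C)(C)C)c(CC=C(C)C)c1OCOCC[Si](C)(C)C | intermediate
10 | lithium trimethoxy[3-prenyl-2,4-bis(SEM-oxy)phenyl]borate | [Li+].CO[B-](OC)(OC)c1ccc(OCOCC[Si](C)(C)C)c(CC=C(C)C)c1OCOCC[Si](C)(C)C | intermediate
11 | 3-prenyl-2,4-bis{[2-(trimethylsilyl)ethoxy]methoxy}phenol | Oc1ccc(OCOCC[Si](C)(C)C)c(CC=C(C)C)c1OCOCC[Si](C)(C)C | intermediate
12 | 3-prenyl-2,4-bis{[2-(trimethylsilyl)ethoxy]methoxy}phenyl trifluoromethanesulfonate | O=S(=O)(Oc1ccc(OCOCC[Si](C)(C)C)c(CC=C(C)C)c1OCOCC[Si](C)(C)C)C(F)(F)F | intermediate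
13 | vinylboronic acid pinacol ester | C=CB1OC(C)(C)C(C)(C)O1 | starting material
14 | 2,4-bis(methoxymethoxy)-3-prenylphenyllithium (ring B aryllithium) | [Li]c1ccc(OCOC)c(CC=C(C)C)c1OCOC | intermediate
15 | lithium [2,4-bis(methoxymethoxy)-3-prenylphenyl](vinyl)(pinacolato)borate | [Li+].C=C[B-]1(OC(C)(C)C(C)(C)O1)c1ccc(OCOC)c(CC=C(C)C)c1OCOC | intermediate
16 | 2-[(1R)-1-[2,4-bis(methoxymethoxy)-3-prenylphenyl]-2-[3-prenyl-2,4-bis(SEM-oxy)phenyl]ethyl]-4,4,5,5-tetramethyl-1,3,2-dioxaborolane | CC1(C)OB(OC1(C)C)[C@H](Cc1ccc(OCOCC[Si](C)(C)C)c(CC=C(C)C)c1OCOCC[Si](C)(C)C)c1ccc(OCOC)c(CC=C(C)C)c1OCOC | intermediate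
17 | 2-[(2R)-2-[2,4-bis(methoxymethoxy)-3-prenylphenyl]-3-[3-prenyl-2,4-bis(SEM-oxy)phenyl]propyl]-4,4,5,5-tetramethyl-1,3,2-dioxaborolane | CC1(C)OB(OC1(C)C)C[C@H](Cc1ccc(OCOCC[Si](C)(C)C)c(CC=C(C)C)c1OCOCC[Si](C)(C)C)c1ccc(OCOC)c(CC=C(C)C)c1OCOC | intermediate
18 | (2R)-2-[2,4-bis(methoxymethoxy)-3-prenylphenyl]-3-[3-prenyl-2,4-bis(SEM-oxy)phenyl]propan-1-ol | OC[C@H](Cc1ccc(OCOCC[Si](C)(C)C)c(CC=C(C)C)c1OCOCC[Si](C)(C)C)c1ccc(OCOC)c(CC=C(C)C)c1OCOC | intermediate
19 | 4-[(2R)-2-[2,4-bis(methoxymethoxy)-3-prenylphenyl]-3-hydroxypropyl]-2-prenylbenzene-1,3-diol | OC[C@H](Cc1ccc(O)c(CC=C(C)C)c1O)c1ccc(OCOC)c(CC=C(C)C)c1OCOC | intermediate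
20 | (3R)-3-[2,4-bis(methoxymethoxy)-3-prenylphenyl]-8-prenyl-3,4-dihydro-2H-chromen-7-ol | COCOc1ccc([C@@H]2COc3c(ccc(O)c3CC=C(C)C)C2)c(OCOC)c1CC=C(C)C | intermediate
21 | Kanzonol X, 4-[(3R)-7-hydroxy-8-prenyl-3,4-dihydro-2H-chromen-3-yl]-2-prenylbenzene-1,3-diol | CC(C)=CCc1c(O)ccc([C@@H]2COc3c(ccc(O)c3CC=C(C)C)C2)c1O | target

**Step count**

Total: 11 steps. Longest linear sequence: 9 steps (steps 3 to 11, from resorcinol through ring A).

**Steps most likely to fail**

1. Step 7. The triflate has an ortho acetal and the migrating ring is substituted at both ortho positions, so oxidative addition and the metallate shift may both be slow. Direct aryl or vinyl transfer from boron to palladium, protodeboronation of 15, or a poorly organised shift with loss of facial control could then take over. Incomplete or misdirected lithiation of 5 (at the benzylic-allylic CH2) would add to this, and a deuterium quench of a sample of 14 is the check.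
   Fallback: auxiliary-controlled benzylation, setting out from aryllithiums 9 and 14 and coming back at 18.
   - Ring A electrophile: aryllithium 9 and paraformaldehyde should give [3-prenyl-2,4-bis(SEM-oxy)phenyl]methanol F1, which CBr4/PPh3 in CH2Cl2 at 0 °C converts into 1-(bromomethyl)-3-prenyl-2,4-bis(SEM-oxy)benzene F2, used without purification.
   - Ring B nucleophile: aryllithium 14 opens ethylene oxide to 2-[2,4-bis(methoxymethoxy)-3-prenylphenyl]ethanol F3. TEMPO (cat.) and PhI(OAc)2 in aqueous MeCN oxidise it to [2,4-bis(methoxymethoxy)-3-prenylphenyl]acetic acid F4. Its mixed pivalic anhydride acylates lithiated (R)-4-benzyloxazolidin-2-one to give (4R)-4-benzyl-3-{[2,4-bis(methoxymethoxy)-3-prenylphenyl]acetyl}oxazolidin-2-one F5.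
   - Union: deprotonation with NaN(SiMe3)2 at –78 °C and Evans alkylation with F2 on the enolate face away from the benzyl group should give the (4R,2'R)-alkylated imide F6, and LiBH4 reduction releases alcohol 18.

2. Step 8. Chloromethyllithium may decompose faster than it is captured by the hindered benzylic boron centre, so that unchanged 16 enters the oxidation and is lost as the secondary carbinol.
   Fallback: two-stage homologation, setting out from 16 and coming back at 17. The longer-lived dichloromethyllithium (CH2Cl2 and LiN(i-Pr)2 in the presence of 16, THF, –78 °C, then ZnCl2, to rt) inserts to give the pinacol [(2R)-1-chloro-2-(ring B aryl)-3-(ring A aryl)propyl]boronate F7 as a mixture of epimers at the chlorinated carbon. K[HB(Oi-Pr)3] then replaces chloride by hydride through a second 1,2-shift to give 17, which is oxidised as in step 8.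

3. Step 11. The acid needed for acetal cleavage may protonate the prenyl double bonds, and the tertiary cations would be captured by the neighbouring phenols (7-OH on ring A, 2'- and 4'-OH on ring B) to close 2,2-dimethylchroman rings.
   Fallback: acetal-to-silyl exchange without a Brønsted acid, setting out from 20 and coming back at 21. TMSOTf and 2,2'-bipyridyl in MeCN at 0 °C convert the aryl MOM ethers (and the free 7-OH) into trimethylsilyl ethers, giving the tris(trimethylsilyl) ether of Kanzonol X F8, which aqueous work-up hydrolyses to 21.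

**Further compounds**

F1 | step 7 | [3-prenyl-2,4-bis{[2-(trimethylsilyl)ethoxy]methoxy}phenyl]methanol | OCc1ccc(OCOCC[Si](C)(C)C)c(CC=C(C)C)c1OCOCC[Si](C)(C)C
F2 | step 7 | 1-(bromomethyl)-3-prenyl-2,4-bis{[2-(trimethylsilyl)ethoxy]methoxy}benzene | BrCc1ccc(OCOCC[Si](C)(C)C)c(CC=C(C)C)c1OCOCC[Si](C)(C)C
F3 | step 7 | 2-[2,4-bis(methoxymethoxy)-3-prenylphenyl]ethan-1-ol | OCCc1ccc(OCOC)c(CC=C(C)C)c1OCOC
F4 | step 7 | [2,4-bis(methoxymethoxy)-3-prenylphenyl]acetic acid | OC(=O)Cc1ccc(OCOC)c(CC=C(C)C)c1OCOC
F5 | step 7 | (4R)-4-benzyl-3-{[2,4-bis(methoxymethoxy)-3-prenylphenyl]acetyl}-1,3-oxazolidin-2-one | O=C(Cc1ccc(OCOC)c(CC=C(C)C)c1OCOC)N1C(=O)OC[C@H]1Cc1ccccc1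
F6 | step 7 | (4R)-4-benzyl-3-[(2R)-2-[2,4-bis(methoxymethoxy)-3-prenylphenyl]-3-[3-prenyl-2,4-bis(SEM-oxy)phenyl]propanoyl]-1,3-oxazolidin-2-one | O=C([C@H](Cc1ccc(OCOCC[Si](C)(C)C)c(CC=C(C)C)c1OCOCC[Si](C)(C)C)c1ccc(OCOC)c(CC=C(C)C)c1OCOC)N1C(=O)OC[C@H]1Cc1ccccc1
F7 | step 8 | 2-[(2R)-1-chloro-2-[2,4-bis(methoxymethoxy)-3-prenylphenyl]-3-[3-prenyl-2,4-bis(SEM-oxy)phenyl]propyl]-4,4,5,5-tetramethyl-1,3,2-dioxaborolane (epimers at C1) | CC1(C)OB(OC1(C)C)C(Cl)[C@H](Cc1ccc(OCOCC[Si](C)(C)C)c(CC=C(C)C)c1OCOCC[Si](C)(C)C)c1ccc(OCOC)c(CC=C(C)C)c1OCOC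
F8 | step 11 | tris(trimethylsilyl) ether of Kanzonol X | CC(C)=CCc1c(O[Si](C)(C)C)ccc([C@@H]2COc3c(ccc(O[Si](C)(C)C)c3CC=C(C)C)C2)c1O[Si](C)(C)C
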